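**Strategy.** Ring B is disconnected at C7–C8 and C9–C10 (drimane numbering). A Diels–Alder reaction joins a ring A vinylcyclohexene, whose diene is C7=C6–C5=C10, to the ester-conjugated C8=C9 bond of ethyl buta-2,3-dienoate. In one operation ring B closes, the quaternary C10 is set under control of the C3 silyloxy stereocentre, C11 arrives on C9, and the untouched allene bond becomes the exocyclic C8=C12 methylene, the feature the step exploits. Afterwards C9 is levelled by enolate protonation, the methylene is masked as its epoxide while a hydroxyl-directed hydrogenation sets the cis ring fusion, isofraxidin is attached by Mitsunobu etherification, and ring A is oxidised and acetoxylated.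

Key step: step 5

Numbering: bicyclic compounds carry drimane numbering (ring A: C1–C5 and C10; ring B: C5–C10; C11 on C9; C12 on C8; gem-dimethyl on C4; C15 methyl on C10); β is the face of the C10 methyl. The target is (2R,5S,9S,10S) in this numbering, with 5β-H (cis-fused), 9α-H and 2α-OAc.

Assumption: (S)-3-hydroxy-2,2-dimethylcyclohexan-1-one (the yeast reduction product of 2,2-dimethylcyclohexane-1,3-dione) is taken as a commercial single enantiomer.

**Step 1**
Reactants: 1 (S)-3-hydroxy-2,2-dimethylcyclohexan-1-one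
Product: 2 (S)-3-[(tert-butyldimethylsilyl)oxy]-2,2-dimethylcyclohexan-1-one
Conditions: TBSCl, imidazole, DMF, rt
Reagents that add atoms: tert-butyldimethylsilyl chloride, CC(C)(C)[Si](C)(C)Cl
Why: Imidazole-assisted silylation protects O3 as the bulky ether that later biases the diene conformation; no stereocentre is touched.

**Step 2**
Reactants: 2 (S)-3-[(tert-butyldimethylsilyl)oxy]-2,2-dimethylcyclohexan-1-one
Product: 4 (3S)-3-[(tert-butyldimethylsilyl)oxy]-2,2,6-trimethylcyclohexan-1-one (C6 epimers), via lithium enolate 3 (not isolated)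
Conditions: LiN(iPr)2, THF, −78 °C; MeI, −78 → 0 °C
Reagents that add atoms: iodomethane, CI
Why: Kinetic enolate alkylation is regiospecific because only C6 carries α-hydrogens (C2 is quaternary), and the new centre (future C10) need not be controlled since it becomes sp2 in step 3.

**Step 3**
Reactants: 4 (3S)-3-[(tert-butyldimethylsilyl)oxy]-2,2,6-trimethylcyclohexan-1-one
Product: 6 (S)-5-[(tert-butyldimethylsilyl)oxy]-2,6,6-trimethylcyclohex-1-en-1-yl trifluoromethanesulfonate, via potassium enolate 5 (not isolated)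
Conditions: KN(SiMe3)2, THF, −78 °C; PhNTf2, −78 °C → rt
Reagents that add atoms: N-phenylbis(trifluoromethanesulfonimide), O=S(=O)(N(c1ccccc1)S(=O)(=O)C(F)(F)F)C(F)(F)F
Why: O-Triflation of the only possible (tetrasubstituted) enolate should give the enol triflate, as in the standard preparation of 2,6,6-trimethylcyclohexenyl triflate.

**Step 4**
Reactants: 6 (S)-5-[(tert-butyldimethylsilyl)oxy]-2,6,6-trimethylcyclohex-1-en-1-yl trifluoromethanesulfonate, 7 tributyl(vinyl)stannane
Product: 8 (S)-tert-butyldimethyl[(2,2,4-trimethyl-3-vinylcyclohex-3-en-1-yl)oxy]silane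
Conditions: Pd(PPh3)4 (5 mol%), LiCl, THF, reflux
Reagents that add atoms: none
Why: Stille cross-coupling (zerovalent palladium, chloride-assisted transmetalation), well precedented for hindered 2,6,6-trimethylcyclohexenyl triflates, installs the vinyl group and completes the C7=C6–C5=C10 diene without touching C3.

**Step 5**
Reactants: 8 (S)-tert-butyldimethyl[(2,2,4-trimethyl-3-vinylcyclohex-3-en-1-yl)oxy]silane, 9 ethyl buta-2,3-dienoate
Product: 10 ethyl 3β-(tert-butyldimethylsilyloxy)drima-5,8(12)-dien-11-oate (10β-methyl; mixture of C9 epimers)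
Conditions: toluene, BHT (cat.), 130 °C, sealed tube
Reagents that add atoms: none
Why: Concerted, asynchronous normal-demand [4+2] cycloaddition (Diels–Alder reaction) of the electron-rich diene C7=C6–C5=C10 with the ester-conjugated C8=C9 bond of the allene, whose distal C8=C12 bond stays behind as the exocyclic methylene; the closest precedent is the thermal addition of acetylenedicarboxylates and allenic esters to 1-vinyl-2,6,6-trimethylcyclohexene. Ring B is closed by intermolecular [4+2] annulation, both new bonds (C7–C8 and C9–C10) forming suprafacially on one face of the diene, not by a tethered exo or endo closure. For regiochemistry, the largest HOMO coefficient should sit on the unsubstituted C7 and the largest LUMO coefficient on the central allene carbon C8, so C7–C8 bonding leads and the ester-bearing C9 ends on the hindered C10. The quaternary C10 is controlled by the (S)-configured C3: with the silyloxy group pseudoequatorial, the 4β-methyl is pseudoaxial and blocks the β face, so the dienophile should add to the α face and the C10 methyl ends β (cis to O3). C9 is not controlled (endo and exo approach of the ester are both expected) and is levelled in step 6. The step needs site selectivity for the conjugated allene bond, which the ester secures, and neutral thermal conditions that the silyl ether tolerates.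

**Step 6**
Reactants: 10 ethyl 3β-(tert-butyldimethylsilyloxy)drima-5,8(12)-dien-11-oate (C9 epimers)
Product: 12 ethyl 3β-(tert-butyldimethylsilyloxy)-9α-H-drima-5,8(12)-dien-11-oate (C11 on the β face), via lithium dienolate 11 (not isolated)
Conditions: LiN(iPr)2, THF, −78 → −40 °C; then AcOH, THF, −78 °C
Reagents that add atoms: none
Why: Deprotonation at C9 gives a planar dienolate, and kinetic α-protonation from the α face (opposite the pseudoaxial C10 methyl) should return the deconjugated ester with 9α-H from both epimers, while a fast cold quench avoids γ-protonation to the conjugated ester.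

**Step 7**
Reactants: 12 ethyl 3β-(tert-butyldimethylsilyloxy)-9α-H-drima-5,8(12)-dien-11-oate
Product: 13 3β-(tert-butyldimethylsilyloxy)drima-5,8(12)-dien-11-ol
Conditions: iBu2AlH, CH2Cl2, −78 → 0 °C
Reagents that add atoms: none
Why: Hydride reduction of the ester to the primary alcohol leaves the silyl ether, both alkenes and all stereocentres untouched.

**Step 8**
Reactants: 13 3β-(tert-butyldimethylsilyloxy)drima-5,8(12)-dien-11-ol
Product: 14 8,12-epoxy-3β-(tert-butyldimethylsilyloxy)drim-5-en-11-ol (epoxide configuration at C8 immaterial)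
Conditions: VO(acac)2 (5 mol%), tBuOOH, CH2Cl2, 0 °C → rt
Reagents that add atoms: tert-butyl hydroperoxide, CC(C)(C)OO
Why: Hydroxyl-directed epoxidation delivers oxygen from the vanadate ester of the homoallylic C11 alcohol to the nearby exocyclic alkene, while the C5=C6 bond, flanked by two quaternary carbons, should stay intact; the epoxide is only a mask and is removed in step 11.

**Step 9**
Reactants: 14 8,12-epoxy-3β-(tert-butyldimethylsilyloxy)drim-5-en-11-ol
Product: 15 8,12-epoxydrim-5-ene-3β,11-diol
Conditions: Bu4NF, THF, 50 °C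
Reagents that add atoms: none
Why: Fluoride cleaves the Si–O bond and frees the 3β-hydroxyl needed as a directing group; the epoxide should survive because its opening by O11 would be a disfavoured 5-endo process.

**Step 10**
Reactants: 15 8,12-epoxydrim-5-ene-3β,11-diol
Product: 16 8,12-epoxy-5β-drimane-3β,11-diol (5β-H, cis-fused)
Conditions: [Ir(cod)(PCy3)(py)]PF6 (10 mol%), H2 (1 atm), CH2Cl2, rt
Reagents that add atoms: none
Why: In this hydroxyl-directed homogeneous hydrogenation the cationic iridium binds the 3β- and C11-hydroxyls, which both sit axially over the β face of C5=C6 in the ring-flipped conformer, so H2 should add to that face and set 5β-H against the intrinsic α preference.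

**Step 11**
Reactants: 16 8,12-epoxy-5β-drimane-3β,11-diol
Product: 18 5β-drim-8(12)-ene-3β,11-diol, via iodohydrin 17 (not isolated)
Conditions: Zn, NaI, NaOAc, AcOH, rt
Reagents that add atoms: none
Why: Reductive deoxygenation: iodide opens the protonated epoxide at the primary C12 and zinc reduces the iodohydrin with β-elimination, regenerating the C8=C12 alkene without touching C9 or the hydroxyls.

**Step 12**
Reactants: 18 5β-drim-8(12)-ene-3β,11-diol, 19 isofraxidin (7-hydroxy-6,8-dimethoxy-2H-chromen-2-one)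
Product: 20 7-{[3β-hydroxy-5β-drim-8(12)-en-11-yl]oxy}-6,8-dimethoxy-2H-chromen-2-one
Conditions: PPh3, DIAD, THF, 0 °C → rt
Reagents that add atoms: none
Why: Mitsunobu etherification activates the primary C11 alcohol as its alkoxyphosphonium ion for displacement by the acidic coumarin 7-hydroxyl, while the neopentyl-type secondary 3β-hydroxyl should not react; no stereocentre is involved.

**Step 13**
Reactants: 20 7-{[3β-hydroxy-5β-drim-8(12)-en-11-yl]oxy}-6,8-dimethoxy-2H-chromen-2-one
Product: 21 7-{[3-oxo-5β-drim-8(12)-en-11-yl]oxy}-6,8-dimethoxy-2H-chromen-2-one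
Conditions: Dess–Martin periodinane, CH2Cl2, rt
Reagents that add atoms: none
Why: Neutral oxidation of the hindered secondary alcohol gives the C3 ketone, and the cis ring fusion cannot epimerise because C5 is not α to the carbonyl (C4 is quaternary).

**Step 14**
Reactants: 21 7-{[3-oxo-5β-drim-8(12)-en-11-yl]oxy}-6,8-dimethoxy-2H-chromen-2-one
Product: 22 7-{[3-(trimethylsilyloxy)-5β-drima-2,8(12)-dien-11-yl]oxy}-6,8-dimethoxy-2H-chromen-2-one
Conditions: TMSOTf, Et3N, CH2Cl2, 0 °C
Reagents that add atoms: trimethylsilyl trifluoromethanesulfonate, C[Si](C)(C)OS(=O)(=O)C(F)(F)F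
Why: Soft enolisation gives a single silyl enol ether because C2 is the only enolisable position, and it keeps the coumarin lactone away from strong base.

**Step 15**
Reactants: 22 7-{[3-(trimethylsilyloxy)-5β-drima-2,8(12)-dien-11-yl]oxy}-6,8-dimethoxy-2H-chromen-2-one
Product: 23 7-{[2α-acetoxy-3-oxo-5β-drim-8(12)-en-11-yl]oxy}-6,8-dimethoxy-2H-chromen-2-one
Conditions: Pb(OAc)4, CH2Cl2, 0 °C → rt
Reagents that add atoms: lead tetraacetate, CC(=O)O[Pb](OC(C)=O)(OC(C)=O)OC(C)=O
Why: Rubottom-type oxidation of the silyl enol ether with tetravalent lead should transfer acetate to C2 on the α face, trans to the axial C10 and 4β methyl groups of the preferred conformer, giving the equatorial 2α-acetate with loss of trimethylsilyl acetate.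

**Compound list**
1 | (S)-3-hydroxy-2,2-dimethylcyclohexan-1-one | O=C1CCC[C@H](O)C1(C)C | starting material
2 | (S)-3-[(tert-butyldimethylsilyl)oxy]-2,2-dimethylcyclohexan-1-one | O=C1CCC[C@H](O[Si](C)(C)C(C)(C)C)C1(C)C | intermediate
3 | lithium enolate of 2 | [Li]OC1=CCC[C@H](O[Si](C)(C)C(C)(C)C)C1(C)C | intermediate
4 | (3S)-3-[(tert-butyldimethylsilyl)oxy]-2,2,6-trimethylcyclohexan-1-one (C6 epimers) | CC1CC[C@H](O[Si](C)(C)C(C)(C)C)C(C)(C)C1=O | intermediate
5 | potassium enolate of 4 | [K]OC1=C(C)CC[C@H](O[Si](C)(C)C(C)(C)C)C1(C)C | intermediate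
6 | (S)-5-[(tert-butyldimethylsilyl)oxy]-2,6,6-trimethylcyclohex-1-en-1-yl trifluoromethanesulfonate | CC1=C(OS(=O)(=O)C(F)(F)F)C(C)(C)[C@@H](O[Si](C)(C)C(C)(C)C)CC1 | intermediate
7 | tributyl(vinyl)stannane | C=C[Sn](CCCC)(CCCC)CCCC | starting material
8 | (S)-tert-butyldimethyl[(2,2,4-trimethyl-3-vinylcyclohex-3-en-1-yl)oxy]silane | C=CC1=C(C)CC[C@H](O[Si](C)(C)C(C)(C)C)C1(C)C | intermediate
9 | ethyl buta-2,3-dienoate | C=C=CC(=O)OCC | starting material
10 | ethyl 3β-(tert-butyldimethylsilyloxy)drima-5,8(12)-dien-11-oate, 10β-methyl, C9 epimers | C=C1CC=C2C(C)(C)[C@@H](O[Si](C)(C)C(C)(C)C)CC[C@]2(C)C1C(=O)OCC | intermediate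
11 | lithium dienolate (C9=C11) of 10 | C=C1CC=C2C(C)(C)[C@@H](O[Si](C)(C)C(C)(C)C)CC[C@]2(C)C1=C(O[Li])OCC | intermediate
12 | ethyl 3β-(tert-butyldimethylsilyloxy)-9α-H-drima-5,8(12)-dien-11-oate | C=C1CC=C2C(C)(C)[C@@H](O[Si](C)(C)C(C)(C)C)CC[C@]2(C)[C@H]1C(=O)OCC | intermediate
13 | 3β-(tert-butyldimethylsilyloxy)drima-5,8(12)-dien-11-ol | C=C1CC=C2C(C)(C)[C@@H](O[Si](C)(C)C(C)(C)C)CC[C@]2(C)[C@H]1CO | intermediate
14 | 8,12-epoxy-3β-(tert-butyldimethylsilyloxy)drim-5-en-11-ol | C1OC12CC=C3C(C)(C)[C@@H](O[Si](C)(C)C(C)(C)C)CC[C@]3(C)[C@H]2CO | intermediate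
15 | 8,12-epoxydrim-5-ene-3β,11-diol | C1OC12CC=C3C(C)(C)[C@@H](O)CC[C@]3(C)[C@H]2CO | intermediate
16 | 8,12-epoxy-5β-drimane-3β,11-diol | C1OC12CC[C@@H]3C(C)(C)[C@@H](O)CC[C@]3(C)[C@H]2CO | intermediate
17 | 12-iodo-5β-drimane-3β,8,11-triol | ICC1(O)CC[C@@H]2C(C)(C)[C@@H](O)CC[C@]2(C)[C@H]1CO | intermediate
18 | 5β-drim-8(12)-ene-3β,11-diol | C=C1CC[C@@H]2C(C)(C)[C@@H](O)CC[C@]2(C)[C@H]1CO | intermediate
19 | isofraxidin (7-hydroxy-6,8-dimethoxy-2H-chromen-2-one) | COc1cc2ccc(=O)oc2c(OC)c1O | starting material
20 | 7-{[3β-hydroxy-5β-drim-8(12)-en-11-yl]oxy}-6,8-dimethoxy-2H-chromen-2-one | C=C1CC[C@@H]2C(C)(C)[C@@H](O)CC[C@]2(C)[C@H]1COc1c(OC)cc2ccc(=O)oc2c1OC | intermediate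
21 | 7-{[3-oxo-5β-drim-8(12)-en-11-yl]oxy}-6,8-dimethoxy-2H-chromen-2-one | C=C1CC[C@@H]2C(C)(C)C(=O)CC[C@]2(C)[C@H]1COc1c(OC)cc2ccc(=O)oc2c1OC | intermediate
22 | 7-{[3-(trimethylsilyloxy)-5β-drima-2,8(12)-dien-11-yl]oxy}-6,8-dimethoxy-2H-chromen-2-one | C=C1CC[C@@H]2C(C)(C)C(O[Si](C)(C)C)=CC[C@]2(C)[C@H]1COc1c(OC)cc2ccc(=O)oc2c1OC | intermediate
23 | 7-{[2α-acetoxy-3-oxo-5β-drim-8(12)-en-11-yl]oxy}-6,8-dimethoxy-2H-chromen-2-one, (2R,5S,9S,10S) | C=C1CC[C@@H]2C(C)(C)C(=O)[C@H](OC(C)=O)C[C@]2(C)[C@H]1COc1c(OC)cc2ccc(=O)oc2c1OC | target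

Total step count: 15
Longest linear sequence: 15 steps (1 → 23)

**Steps most likely to fail**

Step 5 (key cycloaddition). Bonding may occur in the reverse orientation (C8 to the hindered C10), the cycloaddition at the tetrasubstituted diene terminus may be slow enough for allenoate oligomerisation to compete, or the two diene faces may be poorly discriminated. Fallback, setting out from 8 and returning at 13: 8 is heated with the symmetrical dimethyl but-2-ynedioate, which removes the regiochemical question, to give dimethyl 3β-(tert-butyldimethylsilyloxy)drima-5,8-diene-11,12-dioate F1. LiAlH4 should reduce it to 3β-(tert-butyldimethylsilyloxy)drima-5,8-diene-11,12-diol F2. The less hindered C12 hydroxyl is converted (ClCO2Me, pyridine, −20 °C) into 11-hydroxy-3β-(tert-butyldimethylsilyloxy)drima-5,8-dien-12-yl methyl carbonate F3. Palladium-catalysed formate hydrogenolysis (Pd(OAc)2, PBu3, HCO2NH4) of this allylic carbonate should deliver hydride from the metal to the more substituted C9 on the α face, forming the C8=C12 methylene and 13.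

Step 10 (directed hydrogenation). Hydrogen may be delivered to the α face (trans ring fusion) if the hydroxyls do not control the approach, or the cationic iridium may rearrange the spiro-epoxide. Fallback, setting out from 13 and returning at 18: the methylene of 13 is cleaved (OsO4 cat., NaIO4) to 3β-(tert-butyldimethylsilyloxy)-11-hydroxy-12-nordrim-5-en-8-one F4. Its C11 hydroxyl is silylated (tBu2SiHCl, imidazole) to 11-(di-tert-butylsilyloxy)-3β-(tert-butyldimethylsilyloxy)-12-nordrim-5-en-8-one F5. CF3CO2H then protonates C6, and the Si–H bond held over the β face transfers hydride to the C5 cation (directed ionic hydrogenation), giving the cis-fused silyl trifluoroacetate of 3β-(tert-butyldimethylsilyloxy)-11-hydroxy-12-nor-5β-driman-8-one F6. Bu4NF removes both silyl groups to give 3β,11-dihydroxy-12-nor-5β-driman-8-one F7, and methylenation of the C8 ketone with Ph3P=CH2 gives 18.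

Step 15 (acetoxylation at C2). Acetate may enter from the β face, the open face of the alternative half-chair, giving the 2β-acetate. Fallback, setting out from 21 and returning at 23: 21 is hydroxylated at C2 (KN(SiMe3)2, then 2-(phenylsulfonyl)-3-phenyloxaziridine, THF, −78 °C), which by the same facial preference would give 7-{[2β-hydroxy-3-oxo-5β-drim-8(12)-en-11-yl]oxy}-6,8-dimethoxy-2H-chromen-2-one F8. Esterification with acetic acid under Mitsunobu conditions (PPh3, DIAD) then inverts C2 and gives 23.

**Further compounds**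
F1 | step 5 | dimethyl 3β-(tert-butyldimethylsilyloxy)drima-5,8-diene-11,12-dioate | COC(=O)C1CC=C2C(C)(C)[C@@H](O[Si](C)(C)C(C)(C)C)CC[C@]2(C)C=1C(=O)OC
F2 | step 5 | 3β-(tert-butyldimethylsilyloxy)drima-5,8-diene-11,12-diol | OCC1CC=C2C(C)(C)[C@@H](O[Si](C)(C)C(C)(C)C)CC[C@]2(C)C=1CO
F3 | step 5 | 11-hydroxy-3β-(tert-butyldimethylsilyloxy)drima-5,8-dien-12-yl methyl carbonate | COC(=O)OCC1CC=C2C(C)(C)[C@@H](O[Si](C)(C)C(C)(C)C)CC[C@]2(C)C=1CO
F4 | step 10 | 3β-(tert-butyldimethylsilyloxy)-11-hydroxy-12-nordrim-5-en-8-one | O=C1CC=C2C(C)(C)[C@@H](O[Si](C)(C)C(C)(C)C)CC[C@]2(C)[C@H]1CO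
F5 | step 10 | 11-(di-tert-butylsilyloxy)-3β-(tert-butyldimethylsilyloxy)-12-nordrim-5-en-8-one | O=C1CC=C2C(C)(C)[C@@H](O[Si](C)(C)C(C)(C)C)CC[C@]2(C)[C@H]1CO[SiH](C(C)(C)C)C(C)(C)C
F6 | step 10 | silyl trifluoroacetate of 3β-(tert-butyldimethylsilyloxy)-11-hydroxy-12-nor-5β-driman-8-one | O=C1CC[C@@H]2C(C)(C)[C@@H](O[Si](C)(C)C(C)(C)C)CC[C@]2(C)[C@H]1CO[Si](OC(=O)C(F)(F)F)(C(C)(C)C)C(C)(C)C
F7 | step 10 | 3β,11-dihydroxy-12-nor-5β-driman-8-one | O=C1CC[C@@H]2C(C)(C)[C@@H](O)CC[C@]2(C)[C@H]1CO
F8 | step 15 | 7-{[2β-hydroxy-3-oxo-5β-drim-8(12)-en-11-yl]oxy}-6,8-dimethoxy-2H-chromen-2-one | C=C1CC[C@@H]2C(C)(C)C(=O)[C@@H](O)C[C@]2(C)[C@H]1COc1c(OC)cc2ccc(=O)oc2c1OC
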